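**Retrosynthetic overview**
1. The ester C–O bond at O4 is cut last, giving 4-hydroxypyranone 11 and the silyl-protected hydroxy acid 14; 11 comes from its methyl ether 10.
2. The only ring, the 2-pyranone (O1, C2 to C6), is cut at C4–C5 and O1–C6. C2–C3–C4 with the reverse-prenyl group become 3-methoxyacrylic acid 4, and C5–C6(Ph) become the benzoyl carbene equivalent 8.
3. The plan rests on one feature: C4 is an oxygen-bearing sp2 carbon cis to the C2 carboxyl across C3=C4, so in 4 its C–H can be metalated from the carboxylate and joined to the phenacyl unit.
4. Acid 4 comes from methyl 3,3-dimethylpent-4-enoate by formylation, O-methylation and saponification; ylide 8 comes from trimethylsulfoxonium iodide and benzoyl chloride.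
5. One ring is formed (step 5); there is no stereocentre, only the E geometry of 4.

Key step: step 5

Remark on the chemistry: in compounds 3, 4 and 9, E means methoxy trans to the carboxyl carbon, which places the vinylic C3–H of 4 cis to the carboxyl.

**Step 1**
Reactants: 1 methyl 3,3-dimethylpent-4-enoate
Product: 2 methyl 2-formyl-3,3-dimethylpent-4-enoate (racemic, in equilibrium with its enol)
Conditions: LiN(iPr)2 (LDA, 1.1 equiv), THF, −78 °C; HCO2Me (excess), −78 °C to rt; 1 M HCl
Reagents that add atoms: methyl formate, COC=O
Why: Crossed Claisen formylation, in which the lithium ester enolate adds to the small formate and the product is stored as its stabilised enolate until the acid quench, while the neopentyl-type alpha carbon suppresses self-condensation.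

**Step 2**
Reactants: 2 methyl 2-formyl-3,3-dimethylpent-4-enoate
Product: 3 methyl (E)-3-methoxy-2-(2-methylbut-3-en-2-yl)prop-2-enoate
Conditions: Me2SO4, K2CO3, DMF, 0 °C to rt; chromatography
Reagents that add atoms: dimethyl sulfate, COS(=O)(=O)OC
Why: O-alkylation of a formyl ester enolate, where C-methylation is blocked because it would place a quaternary carbon next to a quaternary carbon, and the non-chelated potassium enolate in DMF should react from its W-shaped form (oxygen anti to the ester) to give the E enol ether, in which the ester can stay coplanar with the C=C.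

**Step 3**
Reactants: 3 methyl (E)-3-methoxy-2-(2-methylbut-3-en-2-yl)prop-2-enoate
Product: 4 (E)-3-methoxy-2-(2-methylbut-3-en-2-yl)prop-2-enoic acid
Conditions: LiOH·H2O, THF/MeOH/H2O, 50 °C; then 1 M HCl to pH 3, 0 °C
Reagents that add atoms: lithium hydroxide, [Li+].[OH-]
Why: Saponification by acyl–oxygen cleavage, in which the carboxylate formed no longer accepts nucleophiles and the brief cold acidification avoids acid-catalysed E/Z exchange of the enol ether.

**Step 4**
Reactants: 5 trimethylsulfoxonium iodide; 6 benzoyl chloride
Product: 8 dimethylsulfoxonium benzoylmethylide, via dimethylsulfoxonium methylide 7 (not isolated)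
Conditions: 5 (3 equiv), KOtBu (3 equiv), THF, reflux; then 6 (1 equiv), 0 °C to rt
Reagents that add atoms: none
Why: Corey–Chaykovsky ylide formation followed by C-acylation of the methylide, a second equivalent of which removes the acidic proton to leave the stabilised keto ylide.

**Step 5**
Reactants: 4 (E)-3-methoxy-2-(2-methylbut-3-en-2-yl)prop-2-enoic acid; 8 dimethylsulfoxonium benzoylmethylide
Product: 10 4-methoxy-3-(2-methylbut-3-en-2-yl)-6-phenyl-2H-pyran-2-one, via open-chain keto acid 9 (not isolated)
Conditions: [Cp*RhCl2]2 (2.5 mol%), AgSbF6 (10 mol%), NaOAc (0.5 equiv), 8 (1.5 equiv, added in portions), ClCH2CH2Cl, 80 °C, N2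
Reagents that add atoms: none
Why: Proposed new method: the cationic Cp*Rh carboxylate (trivalent rhodium) should cleave the C3–H of 4 by acetate-assisted concerted metalation–deprotonation to a five-membered rhodacycle, after which ylide 8 binds, loses dimethyl sulfoxide to a rhodium carbene, and migratory insertion plus protodemetalation form the C4–C5 bond (pyranone numbering) and release keto acid 9. The carboxyl oxygen of 9 then adds to the phenyl ketone in a 6-exo-trig closure and the hemiketal loses water, forming O1–C6 and the 2-pyranone ring of 10. The closest known reactions are the trivalent-rhodium annulation of benzoic acids with sulfoxonium ylides to isocoumarins and the carboxylate-directed vinylic C–H annulation of acrylic acids with alkynes to 2-pyranones; pairing a vinylic C–H of a 3-alkoxyacrylic acid with a sulfoxonium ylide is the untested part. No stereocentre is formed. The step needs site selectivity for C3–H, and the E geometry secures it, because this hydrogen (acidified by the geminal oxygen) is the only one that gives a five-membered metallacycle, the vinyl C–H bonds would need six- or seven-membered ones, and the quaternary carbon has no allylic hydrogen. It also needs C–H functionalisation to outrun O-alkylation of the acid by the ylide, which the acetate buffer and portionwise addition of 8 are meant to ensure, and since the process is redox-neutral no copper or silver oxidant is present to attack the vinyl group.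

**Step 6**
Reactants: 10 4-methoxy-3-(2-methylbut-3-en-2-yl)-6-phenyl-2H-pyran-2-one
Product: 11 4-hydroxy-3-(2-methylbut-3-en-2-yl)-6-phenyl-2H-pyran-2-one
Conditions: NaSEt (3 equiv), DMF (degassed), 80 °C; then cold 1 M HCl to pH 3–4
Reagents that add atoms: none
Why: SN2 O-demethylation of a vinylogous methyl ester, whose leaving group is a pyranolate about as weakly basic as a carboxylate, so the soft thiolate attacks the methyl carbon while C4 is shielded from addition–elimination by the neighbouring quaternary carbon and the product rests as its inert sodium salt until the cold quench.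

**Step 7**
Reactants: 12 3-hydroxy-3-methylbutanoic acid
Product: 14 3-methyl-3-(triethylsilyloxy)butanoic acid, via bis-silyl compound 13 (not isolated)
Conditions: Et3SiOTf (2.2 equiv), 2,6-lutidine, CH2Cl2, 0 °C to rt; then THF/H2O, rt
Reagents that add atoms: triethylsilyl trifluoromethanesulfonate, CC[Si](CC)(CC)OS(=O)(=O)C(F)(F)F
Why: Silyl triflate silylation of both the tertiary alcohol and the acid, followed by selective hydrolysis of the much more labile silyl ester, which leaves the tertiary silyl ether in place.

**Step 8**
Reactants: 14 3-methyl-3-(triethylsilyloxy)butanoic acid; 11 4-hydroxy-3-(2-methylbut-3-en-2-yl)-6-phenyl-2H-pyran-2-one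
Product: 16 3-(2-methylbut-3-en-2-yl)-2-oxo-6-phenyl-2H-pyran-4-yl 3-methyl-3-(triethylsilyloxy)butanoate, via acid chloride 15 (not isolated)
Conditions: 14, 1-chloro-N,N,2-trimethylprop-1-en-1-amine, CH2Cl2, 0 °C; then 11, pyridine, 0 °C to rt
Reagents that add atoms: none
Why: Acid chloride O-acylation of an acidic enol, in which the neutral chloroenamine forms the acid chloride without free HCl that would strip the silyl ether, C-acylation and O-to-C acyl shift are excluded because C3 is fully substituted, and reversible pyridine-mediated acyl transfer should settle on the conjugated 4-acyloxy-2-pyranone.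

**Step 9**
Reactants: 16 3-(2-methylbut-3-en-2-yl)-2-oxo-6-phenyl-2H-pyran-4-yl 3-methyl-3-(triethylsilyloxy)butanoate
Product: 17 3-(2-methylbut-3-en-2-yl)-2-oxo-6-phenyl-2H-pyran-4-yl 3-hydroxy-3-methylbutanoate (target)
Conditions: HF·pyridine, pyridine, THF, 0 °C
Reagents that add atoms: none
Why: Fluoride-driven desilylation under buffered acidic conditions, which should remove the triethylsilyl ether without water or alcohol that could cleave the activated enol ester and without strong acid that could dehydrate the tertiary alcohol.

**Compound list**
1 | methyl 3,3-dimethylpent-4-enoate | COC(=O)CC(C)(C)C=C | starting material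
2 | methyl 2-formyl-3,3-dimethylpent-4-enoate (racemic) | COC(=O)C(C=O)C(C)(C)C=C | intermediate
3 | methyl (E)-3-methoxy-2-(2-methylbut-3-en-2-yl)prop-2-enoate | CO/C=C(/C(=O)OC)C(C)(C)C=C | intermediate
4 | (E)-3-methoxy-2-(2-methylbut-3-en-2-yl)prop-2-enoic acid | CO/C=C(/C(=O)O)C(C)(C)C=C | intermediate
5 | trimethylsulfoxonium iodide | C[S+](C)(C)=O.[I-] | starting material
6 | benzoyl chloride | O=C(Cl)c1ccccc1 | starting material
7 | dimethylsulfoxonium methylide (not isolated) | C=S(C)(C)=O | intermediate
8 | dimethylsulfoxonium benzoylmethylide | CS(C)(=O)=CC(=O)c1ccccc1 | intermediate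
9 | (E)-3-methoxy-2-(2-methylbut-3-en-2-yl)-5-oxo-5-phenylpent-2-enoic acid (not isolated) | CO/C(CC(=O)c1ccccc1)=C(/C(=O)O)C(C)(C)C=C | intermediate
10 | 4-methoxy-3-(2-methylbut-3-en-2-yl)-6-phenyl-2H-pyran-2-one | C=CC(C)(C)c1c(OC)cc(-c2ccccc2)oc1=O | intermediate
11 | 4-hydroxy-3-(2-methylbut-3-en-2-yl)-6-phenyl-2H-pyran-2-one | C=CC(C)(C)c1c(O)cc(-c2ccccc2)oc1=O | intermediate
12 | 3-hydroxy-3-methylbutanoic acid | CC(C)(O)CC(=O)O | starting material
13 | triethylsilyl 3-methyl-3-(triethylsilyloxy)butanoate (not isolated) | CC[Si](CC)(CC)OC(=O)CC(C)(C)O[Si](CC)(CC)CC | intermediate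
14 | 3-methyl-3-(triethylsilyloxy)butanoic acid | CC[Si](CC)(CC)OC(C)(C)CC(=O)O | intermediate
15 | 3-methyl-3-(triethylsilyloxy)butanoyl chloride (not isolated) | CC[Si](CC)(CC)OC(C)(C)CC(=O)Cl | intermediate
16 | 3-(2-methylbut-3-en-2-yl)-2-oxo-6-phenyl-2H-pyran-4-yl 3-methyl-3-(triethylsilyloxy)butanoate | C=CC(C)(C)c1c(OC(=O)CC(C)(C)O[Si](CC)(CC)CC)cc(-c2ccccc2)oc1=O | intermediate
17 | 3-(2-methylbut-3-en-2-yl)-2-oxo-6-phenyl-2H-pyran-4-yl 3-hydroxy-3-methylbutanoate | C=CC(C)(C)c1c(OC(=O)CC(C)(C)O)cc(-c2ccccc2)oc1=O | target

**Step count**
Total: 9 steps. Longest linear sequence: 7 steps (1, 2, 3, 5, 6, 8, 9).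

**Steps most likely to fail**

Step 5. Three processes could defeat it: proton transfer from the acid to the ylide followed by O-alkylation to the phenacyl ester, drift of the enol ether to the Z isomer (which has no C–H within reach of the carboxylate), and stalling at the open-chain keto acid. The fallback abandons C–H activation for the classical lactonisation of a 3,5-dioxo ester. It sets out from 1. The lithium enolate of 1 (LiN(iPr)2, THF, −78 °C) is acylated with N-methoxy-N-methylacetamide to methyl 2-acetyl-3,3-dimethylpent-4-enoate F1. The dianion of F1 (LiN(iPr)2, 3 equiv, THF, −78 to 0 °C) is benzoylated at the terminal methyl with methyl benzoate to methyl 2-(2-methylbut-3-en-2-yl)-3,5-dioxo-5-phenylpentanoate F2. Heating F2 with DBU in toluene at reflux closes the lactone with loss of methanol and gives 11, where the route is rejoined at step 8; steps 2 to 6 are bypassed.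

Step 2. The O-methylation could proceed through a chelated or sterically biased enolate and place methoxy cis to the ester (Z), or give a mixture that is hard to separate. The geometry is to be checked by NOE: contact between OCH3 and the gem-dimethyl group is expected only for E. The fallback replaces kinetic alkylation by thermodynamic acetal chemistry. It sets out from 2, which is converted with HC(OMe)3, MeOH and catalytic TsOH into methyl 2-(dimethoxymethyl)-3,3-dimethylpent-4-enoate F3. Methanol is then eliminated from F3 with catalytic TsOH in toluene at reflux with removal of methanol. Under these conditions the two enol ethers interconvert through the oxocarbenium ion, and the isomer with the ester coplanar and cis to hydrogen should accumulate. The route is rejoined at 3; any Z ester from step 2 can be fed into the same equilibration.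

Step 6. The thiolate could add to the ring (at C6 or C2 with ring opening, or at C4 with loss of methoxide) instead of attacking the methyl carbon, and the freed 4-hydroxyl could close onto the vinyl group if the work-up is too acidic. The fallback changes from anionic SN2 cleavage to Lewis-acid ether cleavage. It sets out from 10, which is treated with BBr3 in CH2Cl2 at −78 °C to give the dibromoboryl ether of the 4-hydroxypyranone F4, in which boron masks the oxygen. A cold aqueous NaHCO3 quench then releases 11, where the route is rejoined.

**Further compounds**
F1 | step 5 | methyl 2-acetyl-3,3-dimethylpent-4-enoate | COC(=O)C(C(C)=O)C(C)(C)C=C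
F2 | step 5 | methyl 2-(2-methylbut-3-en-2-yl)-3,5-dioxo-5-phenylpentanoate | COC(=O)C(C(=O)CC(=O)c1ccccc1)C(C)(C)C=C
F3 | step 2 | methyl 2-(dimethoxymethyl)-3,3-dimethylpent-4-enoate | COC(=O)C(C(OC)OC)C(C)(C)C=C
F4 | step 6 | 4-(dibromoboranyloxy)-3-(2-methylbut-3-en-2-yl)-6-phenyl-2H-pyran-2-one | C=CC(C)(C)c1c(OB(Br)Br)cc(-c2ccccc2)oc1=O
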